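**Retrosynthetic overview**
1. Target 12 ⇒ phenol 10 + allyl-TMS. The ring-C aryl–allyl C–C bond is made by oxidising the phenol to a phenoxonium ion (a vinylogous enolonium), so the normally nucleophilic para-carbon is attacked by the nucleophilic allylsilane.
2. 10 ⇒ dehydrodieugenol B (7) + 2-fluoro-6-methoxybenzaldehyde (2): diaryl ether by SNAr, then CHO → OH by Dakin oxidation.
3. 7 ⇒ phenol 5 + allyl-TMS by the same umpolung allylation; 5 ⇒ eugenol (1) + 2 by the same SNAr/Dakin pair.
4. No ring is formed. The three benzene rings are bought (A = eugenol, B and C = 2) and attached in the order A → B → C.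

Assumption: the target has no stereocentre (it is achiral), so no enantiocontrol is needed; allyl-TMS, PhI(OAc)2 and H2O2 are treated as reagents.

**Route**

Step 1
Reactants: 1 eugenol (4-allyl-2-methoxyphenol); 2 2-fluoro-6-methoxybenzaldehyde
Product: 3 2-(4-allyl-2-methoxyphenoxy)-6-methoxybenzaldehyde
Conditions: K2CO3 (2 equiv), DMF, 110 °C, N2
Reagents that add atoms: none
Why: SNAr, in which the eugenol phenoxide displaces the fluoride activated by the ortho-formyl group (Meisenheimer stabilisation), while carbonate is too weak a base to isomerise the allyl group.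

Step 2
Reactants: 3 2-(4-allyl-2-methoxyphenoxy)-6-methoxybenzaldehyde
Product: 5 2-(4-allyl-2-methoxyphenoxy)-6-methoxyphenol, via aryl formate 4 (not isolated)
Conditions: 30% aq H2O2 (1.3 equiv), cat. H2SO4, MeOH, 0 °C → rt
Reagents that add atoms: hydrogen peroxide, OO
Why: Acid-catalysed Dakin (Baeyer–Villiger-type) oxidation, in which the electron-rich 2,6-dioxygenated aryl group migrates to give formate 4 that is methanolysed in situ, and H2O2 without a peracid leaves the isolated allyl alkene untouched.

Step 3
Reactants: 5 2-(4-allyl-2-methoxyphenoxy)-6-methoxyphenol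
Product: 7 4-allyl-2-(4-allyl-2-methoxyphenoxy)-6-methoxyphenol (dehydrodieugenol B), via para-allyl dienone 6 (not isolated)
Conditions: PhI(OAc)2 (0.95 equiv, slow addition), allyl-TMS (5 equiv), HFIP/CH2Cl2 (4:1), −15 → 0 °C
Reagents that add atoms: allyltrimethylsilane, C=CC[Si](C)(C)C
Why: Proposed new method: PhI(OAc)2 in HFIP converts phenol 5 into a phenoxonium ion (a vinylogous enolonium, so the normally nucleophilic para-carbon becomes electrophilic) that is captured at its only unsubstituted position by the π-nucleophile allyl-TMS (β-silyl cation, then desilylation) to give dienone 6, which tautomerises to 7, and any ipso attack at an oxygenated ortho carbon would reach the same product by Cope shift; the closest known reaction type is the hypervalent-iodine oxidative allylation of 4-substituted phenols with allylsilanes in fluorinated alcohols ("aromatic ring umpolung"), here extended to a para-unsubstituted phenol, with a slight deficit of oxidant and excess silane to hold back over-oxidation of the more electron-rich product.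

Step 4
Reactants: 7 dehydrodieugenol B; 2 2-fluoro-6-methoxybenzaldehyde
Product: 8 2-[4-allyl-2-(4-allyl-2-methoxyphenoxy)-6-methoxyphenoxy]-6-methoxybenzaldehyde
Conditions: Cs2CO3 (2 equiv), DMF, 100 °C, N2
Reagents that add atoms: none
Why: SNAr as in step 1, using the more dissociated caesium phenoxide because the phenoxide of 7 is di-ortho-substituted, while the electrophile has its activating formyl group ortho to fluorine and no substituent on the other side of the C–F carbon.

Step 5
Reactants: 8 2-[4-allyl-2-(4-allyl-2-methoxyphenoxy)-6-methoxyphenoxy]-6-methoxybenzaldehyde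
Product: 10 2-[4-allyl-2-(4-allyl-2-methoxyphenoxy)-6-methoxyphenoxy]-6-methoxyphenol, via aryl formate 9 (not isolated)
Conditions: 30% aq H2O2 (1.3 equiv), cat. H2SO4, MeOH, 0 °C → rt
Reagents that add atoms: hydrogen peroxide, OO
Why: Acid-catalysed Dakin oxidation as in step 2, with aryl migration favoured by the two ortho oxygen substituents, in situ methanolysis of formate 9, and both allyl groups inert to H2O2 in the absence of a peracid.

Step 6
Reactants: 10 2-[4-allyl-2-(4-allyl-2-methoxyphenoxy)-6-methoxyphenoxy]-6-methoxyphenol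
Product: 12 4-allyl-2-[4-allyl-2-(4-allyl-2-methoxyphenoxy)-6-methoxyphenoxy]-6-methoxyphenol (target), via para-allyl dienone 11 (not isolated)
Conditions: PhI(OAc)2 (0.95 equiv, slow addition), allyl-TMS (5 equiv), HFIP/CH2Cl2 (4:1), −15 → 0 °C
Reagents that add atoms: allyltrimethylsilane, C=CC[Si](C)(C)C
Why: Proposed new method: as in step 3, only ring C carries a free OH that can ligate iodine(III), so its phenoxonium ion (vinylogous enolonium) is formed selectively and trapped at the free para-carbon by excess allyl-TMS to give dienone 11, which tautomerises to the target, while the ether rings A and B and their weakly nucleophilic terminal alkenes cannot compete with the silane; the closest known reaction type is the hypervalent-iodine oxidative allylation of 4-substituted phenols with allylsilanes in HFIP.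

**Compound list**
1 | eugenol (4-allyl-2-methoxyphenol) | C=CCc1ccc(O)c(OC)c1 | starting material
2 | 2-fluoro-6-methoxybenzaldehyde | O=Cc1c(F)cccc1OC | starting material
3 | 2-(4-allyl-2-methoxyphenoxy)-6-methoxybenzaldehyde | C=CCc1ccc(Oc2cccc(OC)c2C=O)c(OC)c1 | intermediate
4 | 2-(4-allyl-2-methoxyphenoxy)-6-methoxyphenyl formate | C=CCc1ccc(Oc2cccc(OC)c2OC=O)c(OC)c1 | intermediate (not isolated)
5 | 2-(4-allyl-2-methoxyphenoxy)-6-methoxyphenol | C=CCc1ccc(Oc2cccc(OC)c2O)c(OC)c1 | intermediate
6 | 4-allyl-2-(4-allyl-2-methoxyphenoxy)-6-methoxycyclohexa-2,5-dien-1-one (racemic, transient) | C=CCc1ccc(OC2=CC(CC=C)C=C(OC)C2=O)c(OC)c1 | intermediate (not isolated)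
7 | 4-allyl-2-(4-allyl-2-methoxyphenoxy)-6-methoxyphenol (dehydrodieugenol B) | C=CCc1ccc(Oc2cc(CC=C)cc(OC)c2O)c(OC)c1 | intermediate
8 | 2-[4-allyl-2-(4-allyl-2-methoxyphenoxy)-6-methoxyphenoxy]-6-methoxybenzaldehyde | C=CCc1ccc(Oc2cc(CC=C)cc(OC)c2Oc2cccc(OC)c2C=O)c(OC)c1 | intermediate
9 | 2-[4-allyl-2-(4-allyl-2-methoxyphenoxy)-6-methoxyphenoxy]-6-methoxyphenyl formate | C=CCc1ccc(Oc2cc(CC=C)cc(OC)c2Oc2cccc(OC)c2OC=O)c(OC)c1 | intermediate (not isolated)
10 | 2-[4-allyl-2-(4-allyl-2-methoxyphenoxy)-6-methoxyphenoxy]-6-methoxyphenol | C=CCc1ccc(Oc2cc(CC=C)cc(OC)c2Oc2cccc(OC)c2O)c(OC)c1 | intermediate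
11 | 4-allyl-2-[4-allyl-2-(4-allyl-2-methoxyphenoxy)-6-methoxyphenoxy]-6-methoxycyclohexa-2,5-dien-1-one (racemic, transient) | C=CCc1ccc(Oc2cc(CC=C)cc(OC)c2OC2=CC(CC=C)C=C(OC)C2=O)c(OC)c1 | intermediate (not isolated)
12 | 4-allyl-2-[4-allyl-2-(4-allyl-2-methoxyphenoxy)-6-methoxyphenoxy]-6-methoxyphenol (achiral) | C=CCc1ccc(Oc2cc(CC=C)cc(OC)c2Oc2cc(CC=C)cc(OC)c2O)c(OC)c1 | target

**Totals**
Total step count: 6. Longest linear sequence: 6 steps (1 → 3 → 5 → 7 → 8 → 10 → 12).

**Three steps most likely to fail, with fallbacks**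

Step 3 (oxidative allylation of 5). The risks are over-oxidation of the more electron-rich product, oxidative para–para dimerisation, and capture of the cation by solvent or acetate. The fallback sets out from 5 and replaces the oxidative C–C bond formation by a sigmatropic one. O-Allylation of 5 (allyl bromide, K2CO3, acetone, reflux) gives the allyl aryl ether 2-(allyloxy)-1-(4-allyl-2-methoxyphenoxy)-3-methoxybenzene F1. Heating F1 in N,N-diethylaniline at 190–200 °C starts a para-Claisen sequence, because both ortho positions are blocked. The first [3,3] shift gives the ortho-dienone 6-allyl-2-(4-allyl-2-methoxyphenoxy)-6-methoxycyclohexa-2,4-dien-1-one F2, and a Cope shift moves the allyl group to the para carbon. This delivers dienone 6 of the main route, which tautomerises, so the fallback comes back to the route at 7.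

Step 6 (oxidative allylation of 10). The risks are the same as in step 3, on a larger substrate with two allyl arenes present. The fallback sets out from 10. O-Allylation (allyl bromide, K2CO3, acetone, reflux) gives 2-(allyloxy)-1-[4-allyl-2-(4-allyl-2-methoxyphenoxy)-6-methoxyphenoxy]-3-methoxybenzene F3. Thermolysis (N,N-diethylaniline, 190–200 °C) gives the ortho-dienone 6-allyl-2-[4-allyl-2-(4-allyl-2-methoxyphenoxy)-6-methoxyphenoxy]-6-methoxycyclohexa-2,4-dien-1-one F4 by Claisen shift. A Cope shift then gives dienone 11 of the main route, which tautomerises, so the fallback comes back to the route at 12.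

Step 4 (SNAr with the hindered phenol 7). The di-ortho-substituted phenoxide may react too slowly with 2. The fallback sets out from 7 and uses a copper-catalysed Ullmann coupling with a protected ring-C bromide, so the aldehyde and the Dakin step are not needed. Commercial 2-bromo-6-methoxyphenol is protected (MOMCl, K2CO3, acetone) as 1-bromo-3-methoxy-2-(methoxymethoxy)benzene F5. Coupling of 7 with F5 (CuI, picolinic acid, K3PO4, DMSO, 90 °C) gives the MOM ether 1-[4-allyl-2-(4-allyl-2-methoxyphenoxy)-6-methoxyphenoxy]-3-methoxy-2-(methoxymethoxy)benzene F6. Cleavage of the MOM group (HCl, MeOH, 50 °C; allyl groups are stable) gives phenol 10, so the fallback comes back to the route at 10 and skips 8 and step 5.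

**Further compounds**
F1 | step 3 | 2-(allyloxy)-1-(4-allyl-2-methoxyphenoxy)-3-methoxybenzene | C=CCOc1c(OC)cccc1Oc1ccc(CC=C)cc1OC
F2 | step 3 | 6-allyl-2-(4-allyl-2-methoxyphenoxy)-6-methoxycyclohexa-2,4-dien-1-one (racemic, transient) | O=C1C(Oc2ccc(CC=C)cc2OC)=CC=CC1(CC=C)OC
F3 | step 6 | 2-(allyloxy)-1-[4-allyl-2-(4-allyl-2-methoxyphenoxy)-6-methoxyphenoxy]-3-methoxybenzene | C=CCOc1c(OC)cccc1Oc1c(OC)cc(CC=C)cc1Oc1ccc(CC=C)cc1OC
F4 | step 6 | 6-allyl-2-[4-allyl-2-(4-allyl-2-methoxyphenoxy)-6-methoxyphenoxy]-6-methoxycyclohexa-2,4-dien-1-one (racemic, transient) | O=C1C(Oc2c(OC)cc(CC=C)cc2Oc2ccc(CC=C)cc2OC)=CC=CC1(CC=C)OC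
F5 | step 4 | 1-bromo-3-methoxy-2-(methoxymethoxy)benzene | COCOc1c(Br)cccc1OC
F6 | step 4 | 1-[4-allyl-2-(4-allyl-2-methoxyphenoxy)-6-methoxyphenoxy]-3-methoxy-2-(methoxymethoxy)benzene | C=CCc1ccc(Oc2cc(CC=C)cc(OC)c2Oc2cccc(OC)c2OCOC)c(OC)c1
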